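## Structural features

The target is (7R,8R,8aS)-5-chloro-7,8-dihydroxy-7-methyl-1,7,8,8a-tetrahydro-6H-isochromen-6-one with a (1E,3E,5R,6S)-6-hydroxy-3,5-dimethylhepta-1,3-dienyl chain at C3. A dihydropyran ring A (O2, C1, C8a, C4a, C4, C3) is fused through C4a–C8a to a cyclohexenone ring B (C4a, C5, C6, C7, C8, C8a). O2–C3=C4–C4a=C5(Cl)–C6=O is a linearly conjugated push–pull chromophore (a doubly vinylogous ester) that runs on into the side-chain diene, so the molecule is sensitive to acid, to electrophiles and oxidants at C4/C5 and the diene, and to hydrogenolysis. Ring B carries three contiguous stereocentres, the quaternary methyl carbinol C7, the secondary carbinol C8 and the ring-fusion methine C8a, with the C7 oxygen, the C8 oxygen and C1 all on one face; the side chain carries a remote anti pair, C5′ (methyl) next to C6′ (carbinol). The C8 carbinol is a β-hydroxy ketone through C7 and a vinylogous aldol through C8a (retro-aldol, dehydration), C8a–H is the vinylogous α-proton of the enone (epimerisable), and C7 is a tertiary α-ketol. The real difficulty is the all-cis C7/C8/C8a triad beside an enolisable position, together with the timing of the chlorine, which is only unambiguous on a 1,3-dicarbonyl C5 before the polyene exists. The feature used: C8a is γ to the C6 carbonyl through C4a=C5, so C8–C8a is a vinylogous aldol bond; with C7 quaternary and C5 fully substituted, C8a–H2 of a monocyclic ring A pyranylidene ketone is the only enolisable C–H, and the C7 oxygen lies between the enolate oxygen O6 and the C8 aldehyde oxygen, where one metal can tie all three together.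

## Logic of the disconnections

**26 ⇒ 25.** Only the O–Si bond at C6′ is cut. The secondary hydroxyl must be masked because it would be oxidised in step 15 and would compete as a ligand in step 16. There is no skeletal gain. The forward step must be a non-basic fluoride cleavage, since the product is a β-hydroxy ketone.

**25 ⇒ 24 (key).** The C8–C8a bond is cut; ring B opens and C8 and C8a disappear as stereocentres, leaving C7 as the only stereocentre of the core. The forward step must enolise at C8a only and must set two centres from C7. Conformational analysis shows that a chelate between O7 and O8 alone fixes only the cis-diol: if O7 stands perpendicular to the dienolate, C1 comes out trans to the diol. The target requires O7 in the dienolate plane (syn to O6), the C7 methyl perpendicular and the aldehyde oxygen pointing back towards O6. Hence 24 keeps a free C7 hydroxyl, so that a single magnesium can bind O6, O7 and O8.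

**24 ⇒ 23.** No skeletal bond is cut; C8 is taken back to the alcohol level because an α-hydroxy aldehyde beside a ketone cannot be stored. The forward step must oxidise a neopentyl primary alcohol without cleaving the 1,2-diol or touching the polyene.

**23 ⇒ 21 (through 22).** The O2–C3 bond is cut, opening ring A to a δ-hydroxy ynenone, and the C1, C7 and C8 oxygens are masked. A free C7 hydroxyl cannot be carried further back: an α′-hydroxy 1,3-diketone or its enol triflate closes onto C4a to give a 3(2H)-furanone. O7 and O8 therefore travel as one isopropylidene acetal and are released together with the C1 hydroxyl before ring A exists. The forward step needs hydrolysis that spares the secondary silyl ether and a 6-endo addition at C3.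

**21 ⇒ 20 + 9.** The C4–C4a bond (sp–sp2) is cut. This separates the whole side chain, with both of its stereocentres, from the core and makes the route convergent. The forward coupling must take the C4a–O sulfonate and leave the C5–Cl bond.

**20 ⇒ 19 ⇒ 18.** The C4a–O sulfonate and the C5–Cl bond are removed. Chlorine is placed on the doubly activated C5 of a 1,3-diketone, where no other nucleophilic carbon competes. The forward sulfonylation must choose O4a over O6; the quaternary, oxygenated C7 next to O6 is relied on for this.

**18 ⇒ 15 + 17; 17 ⇒ 16.** The C5–C6 bond is cut (crossed Claisen). This gives a four-carbon ketone carrying C5, C4a, C8a and C1 and a non-enolisable ester carrying C6, C7 and C8. The forward step needs kinetic enolisation at the methyl group and a silyl ether on the β-oxygen that survives the base.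

**15 ⇒ 14 ⇒ 13 ⇒ 12 ⇒ 10 + 11.** The C7–C8 bond is cut. The quaternary centre comes from 10 by self-regeneration of the stereocentre: the acetal carbon of 12 remembers the configuration, and the one-carbon electrophile enters where the hydrogen was (retention), which gives the C7 configuration of 26. C8 is introduced as a free hydroxymethyl group, because a benzyl-type ether could not be removed later beside the vinyl chloride and polyene. 10 is used as the free acid, so no saponification is needed.

**9 ⇒ 8 ⇒ 6 + 7; 6 ⇒ 4 + 5; 4 ⇒ 3 ⇒ 2 ⇒ 1.** The C1′=C2′ and C3′=C4′ double bonds are cut as two carbonyl olefinations, each E-selective with a stabilised phosphorus reagent. The C5′–CH3 bond is cut back to 1, whose carbinol centre directs the methylation anti. The forward steps must not epimerise the α-branched aldehyde 4.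

## Other disconnections considered

**Alternative 1:** The cut goes through O2–C1 and C4a–C8a together, so both rings open in one operation. Forward, Et3N would isomerise the open-chain ynedione A1 to the 1,3-diacylallene A2. Its 1-oxadiene O2=C3–C4=C4a would add on heating to the vinyl group tethered at C8 (intramolecular oxa-Diels–Alder reaction) and give the 5-deschloro bicycle A3 as its C7/C8 acetonide.
- In favour: two bonds and two rings in one step, no aldehyde or free α-ketol, and C7 and C8 fixed beforehand in a rigid dioxolane. On ring-forming economy and on the security of C8 this plan is the better one.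
- Against: A2 is a doubly activated allene that can dimerise, add the amine or cycloisomerise to a furan. The dienophile is an unactivated vinyl group, so heat is needed while the side-chain diene offers competing pericyclic pathways. C8a is still set by substrate control (tether and endo/exo mode). Chlorine must be introduced on A3 afterwards, in competition with C4 and the diene. A1 needs its own synthesis of a vinyl diol segment with two stereocentres.
- Comparison: structurally it builds more per step. Mechanistically it exchanges the diastereoselectivity question of a polar aldol for the periselectivity question of a thermal cycloaddition of a labile allene; neither is clearly safer. In step count the double ring closure is largely paid for by the late chlorination and the longer route to A1, so the two plans should be of similar length.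

**Alternative 2:** The cut is the C4a=C5 double bond. Forward, LiCl and i-Pr2NEt would deprotonate the α-chloro-β-ketophosphonate A4 at C5, and the carbanion would olefinate the ynone carbonyl C4a intramolecularly (Horner–Wadsworth–Emmons reaction), closing ring B as the 3-alkynyl-2-chlorocyclohexenone A5.
- In favour: chlorine, enone and ring arise together with no regiochemical question, the conditions are mild, and no stereocentre is formed in the ring closure. On the stereochemical risk of the key step itself this plan is better than the chosen one.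
- Against: all three stereocentres must already be in the open chain. C8a there is α to the ynone carbonyl and β to the C8 oxygen, so the base that forms the phosphonate anion can epimerise it or expel the acetonide oxygen. The ynone is also a Michael acceptor, and olefination of a ketone by a hindered chlorinated phosphonate is slow. After the key step ring A is still open, so selective primary desilylation, oxa-Michael closure and removal of two further protecting groups follow (at least three steps against one).
- Comparison: structurally it closes the same ring but leaves ring A and the C8–C8a pair to other steps. Mechanistically it is a robust reaction type applied to a base-sensitive β-alkoxy ketone. It is longer both before and after the key step; it is equal only in placing chlorine early.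

**Alternative 3:** The cut is C4–C4a together with O2–C3. Forward, Pd(PPh3)4 and CuI would couple the ring B enol triflate A6 with the terminal dienynol A7, and the C1 hydroxyl of the coupling product would add to C3 in the same flask to give the target as its C7/C8 acetonide A8.
- In favour: it is the most convergent plan, the polyene meets the fewest steps, and the stereotriad is complete and locked in a ring before the sensitive chromophore exists. In convergence it is better than the chosen plan; in the number of steps after the key step (one) it is equal; and the coupling/oxa-Michael pair is the same chemistry as steps 13 and 14 here.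
- Against: A6 is a densely functionalised, enantiopure 2-chlorocyclohexane-1,3-dione derivative. Its C8a is α to the C4a carbonyl and β to O8 (epimerisation, elimination), its triflation has the same regiochemical question as step 12, and its synthesis must create C8 and C8a in extra stereoselective steps. The last step would hydrolyse a cis-fused ring acetonide beside a ketone on the finished, acid-sensitive target, which is harder than cleaving the terminal dioxolane before ring A exists.
- Comparison: structurally the same two ring A bonds are made, but last. Mechanistically the coupling is identical, while the stereochemistry moves from one ring-closing aldol into a longer ring B synthesis. The sequence after fragment union is shorter, but the preparation of A6 is longer and less certain than that of the two chiral-pool fragments used here.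

Key step: step 16

Assumption: the C4a=C5 geometry is not controlled in 20–24; 20–22 are drawn E (triflate or alkynyl cis to the C6 carbonyl, as expected from a chelated diketonate), 23–24 are drawn Z (the geometry that closes ring B), and 19 is drawn as the diketo form without configuration at the enolisable C–Cl carbon. Either isomer converges, because C4a–C5 is a single bond in the dienolates of steps 14 and 16.

## Route

Step 1
Reactants: 1 ethyl (S)-3-hydroxybutanoate
Product: 2 ethyl (2S,3S)-3-hydroxy-2-methylbutanoate
Conditions: LiN(i-Pr)2 (2.2 equiv), THF, −78 → −20 °C; MeI, DMPU, −78 → 0 °C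
Reagents that add atoms: iodomethane, CI
Why: Fráter–Seebach alkylation: the chelated lithium alkoxide–enolate dianion is methylated anti to the C3 methyl group, which sets C2 (the future C5′) anti to the existing carbinol centre.

Step 2
Reactants: 2 ethyl (2S,3S)-3-hydroxy-2-methylbutanoate
Product: 3 ethyl (2S,3S)-3-[(tert-butyldimethylsilyl)oxy]-2-methylbutanoate
Conditions: TBSCl, imidazole, DMF, rt
Reagents that add atoms: tert-butyldimethylsilyl chloride, CC(C)(C)[Si](C)(C)Cl
Why: Standard silylation of a secondary alcohol; the group must survive base, zerovalent palladium and mild acid up to the last step.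

Step 3
Reactants: 3 ethyl (2S,3S)-3-[(tert-butyldimethylsilyl)oxy]-2-methylbutanoate
Product: 4 (2S,3S)-3-[(tert-butyldimethylsilyl)oxy]-2-methylbutanal
Conditions: i-Bu2AlH (1.1 equiv), CH2Cl2, −78 °C; MeOH, aq. KNaC4H4O6
Reagents that add atoms: none
Why: Partial reduction of the ester: the aluminium hemiacetal is stable at −78 °C and gives the aldehyde only on work-up; the α-centre is not exposed to base and the crude aldehyde is used at once.

Step 4
Reactants: 4 (2S,3S)-3-[(tert-butyldimethylsilyl)oxy]-2-methylbutanal; 5 2-(triphenylphosphoranylidene)propanal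
Product: 6 (2E,4R,5S)-5-[(tert-butyldimethylsilyl)oxy]-2,4-dimethylhex-2-enal
Conditions: toluene, 90 °C
Reagents that add atoms: none
Why: Wittig olefination with a stabilised formyl ylide gives the (E)-trisubstituted enal (the C3′=C4′ bond); the weakly basic ylide should not enolise the α-branched aldehyde.

Step 5
Reactants: 6 (2E,4R,5S)-5-[(tert-butyldimethylsilyl)oxy]-2,4-dimethylhex-2-enal; 7 diethyl [3-(trimethylsilyl)prop-2-yn-1-yl]phosphonate
Product: 9 (3E,5E,7R,8S)-8-[(tert-butyldimethylsilyl)oxy]-5,7-dimethylnona-3,5-dien-1-yne, via C-silylated dienyne 8 (not isolated)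
Conditions: LiN(SiMe3)2, THF, −78 → 0 °C; then K2CO3, MeOH, rt
Reagents that add atoms: none
Why: Horner–Wadsworth–Emmons olefination with the propargylic phosphonate anion forms the C1′=C2′ bond with E selectivity, and methanolysis of the C(sp)–Si bond in the same flask frees the terminal alkyne; a minor Z isomer would be removed by chromatography.

Step 6
Reactants: 10 (S)-lactic acid; 11 pivalaldehyde
Product: 12 (2S,5S)-2-tert-butyl-5-methyl-1,3-dioxolan-4-one
Conditions: TsOH·H2O (cat.), H2SO4 (cat.), pentane, reflux (−H2O); crystallisation at −78 °C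
Reagents that add atoms: none
Why: Acid-catalysed acetalisation with azeotropic removal of water; the cis isomer is thermodynamically preferred and crystallises, storing the lactic acid configuration in the acetal carbon (self-regeneration of stereocentres).

Step 7
Reactants: 12 (2S,5S)-2-tert-butyl-5-methyl-1,3-dioxolan-4-one
Product: 13 (2S,5R)-2-tert-butyl-5-(hydroxymethyl)-5-methyl-1,3-dioxolan-4-one
Conditions: LiN(i-Pr)2, THF, −78 °C; CH2O (gas), −78 °C; aq. NH4Cl
Reagents that add atoms: formaldehyde, C=O
Why: Aldol addition of the lithium enolate to formaldehyde; the tert-butyl group shields one face, so the hydroxymethyl group enters trans to it and takes the place of the original hydrogen (overall retention), which sets the quaternary C7.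

Step 8
Reactants: 13 (2S,5R)-2-tert-butyl-5-(hydroxymethyl)-5-methyl-1,3-dioxolan-4-one
Product: 15 methyl (4R)-2,2,4-trimethyl-1,3-dioxolane-4-carboxylate, via diol methyl ester 14 (not isolated)
Conditions: HCl (cat., from AcCl), MeOH, 50 °C; then Me2C(OMe)2, TsOH·H2O (cat.), acetone, rt
Reagents that add atoms: methanol, CO; 2,2-dimethoxypropane, COC(C)(C)OC
Why: Acid-catalysed methanolysis opens the acylal to the methyl ester and frees both hydroxyls, and acetal exchange then ties O7 and O8 into one dioxolane; the quaternary centre cannot epimerise.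

Step 9
Reactants: 16 4-hydroxybutan-2-one
Product: 17 4-[(triethylsilyl)oxy]butan-2-one
Conditions: Et3SiCl, imidazole, CH2Cl2, 0 °C
Reagents that add atoms: chlorotriethylsilane, CC[Si](Cl)(CC)CC
Why: Silylation of the primary alcohol under a base too mild to cause β-elimination to the enone; the triethylsilyl group is chosen because it is lost with the dioxolane in step 14.

Step 10
Reactants: 17 4-[(triethylsilyl)oxy]butan-2-one; 15 methyl (4R)-2,2,4-trimethyl-1,3-dioxolane-4-carboxylate
Product: 18 5-[(triethylsilyl)oxy]-1-[(4R)-2,2,4-trimethyl-1,3-dioxolan-4-yl]pentane-1,3-dione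
Conditions: 17 (2.2 equiv), LiN(i-Pr)2 (2.3 equiv), THF, −78 °C; then 15, −78 → −30 °C; aq. NH4Cl
Reagents that add atoms: none
Why: Crossed Claisen condensation: kinetic deprotonation of the methyl group gives the terminal lithium enolate, which acylates the non-enolisable, α-alkoxy-activated ester to form C5–C6; a second equivalent of enolate deprotonates the diketone and drives the equilibrium.

Step 11
Reactants: 18 5-[(triethylsilyl)oxy]-1-[(4R)-2,2,4-trimethyl-1,3-dioxolan-4-yl]pentane-1,3-dione
Product: 19 2-chloro-5-[(triethylsilyl)oxy]-1-[(4R)-2,2,4-trimethyl-1,3-dioxolan-4-yl]pentane-1,3-dione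
Conditions: NCS (1.0 equiv), CH2Cl2, 0 °C → rt
Reagents that add atoms: N-chlorosuccinimide, O=C1CCC(=O)N1Cl
Why: Electrophilic chlorination of the enol of a 1,3-diketone at the doubly activated carbon (C5), the only nucleophilic carbon present at this stage; one equivalent limits dichlorination.

Step 12
Reactants: 19 2-chloro-5-[(triethylsilyl)oxy]-1-[(4R)-2,2,4-trimethyl-1,3-dioxolan-4-yl]pentane-1,3-dione
Product: 20 (3E)-4-chloro-5-oxo-1-[(triethylsilyl)oxy]-5-[(4R)-2,2,4-trimethyl-1,3-dioxolan-4-yl]pent-3-en-3-yl trifluoromethanesulfonate
Conditions: Tf2O, i-Pr2NEt, CH2Cl2, −78 °C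
Reagents that add atoms: trifluoromethanesulfonic anhydride, O=S(=O)(OS(=O)(=O)C(F)(F)F)C(F)(F)F
Why: O-Sulfonylation of the diketone enolate (enol triflate formation); O4a is flanked by a methylene whereas O6 is shielded by the quaternary dioxolane carbon and made less basic by its α-oxygen, so the triflate should form at C4a.

Step 13
Reactants: 20 (3E)-4-chloro-5-oxo-1-[(triethylsilyl)oxy]-5-[(4R)-2,2,4-trimethyl-1,3-dioxolan-4-yl]pent-3-en-3-yl trifluoromethanesulfonate; 9 (3E,5E,7R,8S)-8-[(tert-butyldimethylsilyl)oxy]-5,7-dimethylnona-3,5-dien-1-yne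
Product: 21 (2E,6E,8E,10R,11S)-11-[(tert-butyldimethylsilyl)oxy]-2-chloro-8,10-dimethyl-3-{2-[(triethylsilyl)oxy]ethyl}-1-[(4R)-2,2,4-trimethyl-1,3-dioxolan-4-yl]dodeca-2,6,8-trien-4-yn-1-one
Conditions: Pd(PPh3)4 (5 mol %), CuI (10 mol %), i-Pr2NH, THF, 0 °C → rt
Reagents that add atoms: none
Why: Sonogashira coupling: zerovalent palladium inserts into the C4a–OTf bond of the vinylogous mixed anhydride far faster than into the C5–Cl bond, and the copper acetylide of 9 delivers the dienynyl group to form C4–C4a.

Step 14
Reactants: 21 (2E,6E,8E,10R,11S)-11-[(tert-butyldimethylsilyl)oxy]-2-chloro-8,10-dimethyl-3-{2-[(triethylsilyl)oxy]ethyl}-1-[(4R)-2,2,4-trimethyl-1,3-dioxolan-4-yl]dodeca-2,6,8-trien-4-yn-1-one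
Product: 23 (1Z,3R)-1-{6-[(1E,3E,5R,6S)-6-[(tert-butyldimethylsilyl)oxy]-3,5-dimethylhepta-1,3-dien-1-yl]-2,3-dihydro-4H-pyran-4-ylidene}-1-chloro-3,4-dihydroxy-3-methylbutan-2-one, via triol ynenone 22 (not isolated)
Conditions: AcOH–THF–H2O (3:1:1), 40 °C; then Et3N, CH2Cl2, rt
Reagents that add atoms: none
Why: Aqueous acetic acid removes the primary triethylsilyl ether and hydrolyses the terminal dioxolane, while the hindered secondary tert-butyldimethylsilyl ether should persist; the C1 hydroxyl then adds to C3, the δ-carbon of the ynenone, in a 6-endo-dig oxa-Michael (1,6-) addition, and γ-protonation of the allenyl dienolate gives the push–pull pyranylidene ketone.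

Step 15
Reactants: 23 (1Z,3R)-1-{6-[(1E,3E,5R,6S)-6-[(tert-butyldimethylsilyl)oxy]-3,5-dimethylhepta-1,3-dien-1-yl]-2,3-dihydro-4H-pyran-4-ylidene}-1-chloro-3,4-dihydroxy-3-methylbutan-2-one
Product: 24 (2R,4Z)-4-{6-[(1E,3E,5R,6S)-6-[(tert-butyldimethylsilyl)oxy]-3,5-dimethylhepta-1,3-dien-1-yl]-2,3-dihydro-4H-pyran-4-ylidene}-4-chloro-2-hydroxy-2-methyl-3-oxobutanal
Conditions: SO3·pyridine, DMSO, i-Pr2NEt, CH2Cl2, 0 °C
Reagents that add atoms: none
Why: Parikh–Doering oxidation takes the primary alcohol to the aldehyde at 0 °C without glycol cleavage; the tertiary C7 hydroxyl cannot be oxidised and the crude α-hydroxy aldehyde is used at once.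

Step 16
Reactants: 24 (2R,4Z)-4-{6-[(1E,3E,5R,6S)-6-[(tert-butyldimethylsilyl)oxy]-3,5-dimethylhepta-1,3-dien-1-yl]-2,3-dihydro-4H-pyran-4-ylidene}-4-chloro-2-hydroxy-2-methyl-3-oxobutanal
Product: 25 (7R,8R,8aS)-3-[(1E,3E,5R,6S)-6-[(tert-butyldimethylsilyl)oxy]-3,5-dimethylhepta-1,3-dien-1-yl]-5-chloro-7,8-dihydroxy-7-methyl-1,7,8,8a-tetrahydro-6H-isochromen-6-one
Conditions: MgBr2·OEt2 (1.2 equiv), i-Pr2NEt (2.5 equiv), CH2Cl2, −20 → 0 °C; aq. NH4Cl
Reagents that add atoms: none
Why: The amine deprotonates the C7 hydroxyl and MgBr2 holds the alkoxide and the C6 carbonyl in a five-membered chelate, which acidifies the only enolisable C–H (C8a–H2, γ to C6 through C4a=C5) so that i-Pr2NEt can form the cross-conjugated magnesium dienolate (C8a=C4a, C5=C6–O–Mg), in which C4a–C5 is a single bond and both geometrical isomers of 24 converge. Its γ-carbon C8a adds to the non-enolisable C8 aldehyde, an intramolecular vinylogous aldol addition whose closest known type is the cyclisation of γ-enolisable enones onto tethered aldehydes under soft enolisation or amine base. Ring B closes in the 6-(enolendo)-exo-trig mode, with C8 as the out-of-plane atom above the planar dienolate. C8a is controlled by C7 through the O6–Mg–O7 chelate: with the C7 oxygen held in the dienolate plane, the methyl and formyl groups stand perpendicular on opposite faces, the formyl carbon can only reach the C8a face on its own side, and C1 (which stays in the plane of ring A) ends up cis to the C7 oxygen. C8 is controlled by the same metal: the aldehyde oxygen can become its third ligand only when C=O points back over the forming ring towards O6 (pseudo-axial oxygen, H8 outwards), which gives the 7,8-cis-diol, and the all-cis aldolate is also the only diastereomer in which O6, O7 and O8 can share one magnesium, so reversal of the aldol should feed the same isomer. The step needs γ-selectivity (secured by the fully substituted C5, the quaternary C7 and the non-enolisable aldehyde), one organising metal (hence close to one equivalent of MgBr2·OEt2, since a second magnesium chelating only O7 and O8 would turn the C7 oxygen perpendicular and deliver the C8a epimer) and a low temperature to suppress E1cB loss of the C8 oxygen.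

Step 17
Reactants: 25 (7R,8R,8aS)-3-[(1E,3E,5R,6S)-6-[(tert-butyldimethylsilyl)oxy]-3,5-dimethylhepta-1,3-dien-1-yl]-5-chloro-7,8-dihydroxy-7-methyl-1,7,8,8a-tetrahydro-6H-isochromen-6-one
Product: 26 (7R,8R,8aS)-5-chloro-7,8-dihydroxy-3-[(1E,3E,5R,6S)-6-hydroxy-3,5-dimethylhepta-1,3-dien-1-yl]-7-methyl-1,7,8,8a-tetrahydro-6H-isochromen-6-one
Conditions: HF·pyridine, pyridine, THF, 0 °C → rt
Reagents that add atoms: none
Why: Fluoride cleavage of the secondary silyl ether under buffered, non-basic conditions, which should avoid retro-aldol reaction, dehydration and C8a epimerisation of the β-hydroxy ketone.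

## Compound list

1 | ethyl (S)-3-hydroxybutanoate | CCOC(=O)C[C@H](C)O | starting material
2 | ethyl (2S,3S)-3-hydroxy-2-methylbutanoate | CCOC(=O)[C@@H](C)[C@H](C)O | intermediate
3 | ethyl (2S,3S)-3-[(tert-butyldimethylsilyl)oxy]-2-methylbutanoate | CCOC(=O)[C@@H](C)[C@H](C)O[Si](C)(C)C(C)(C)C | intermediate
4 | (2S,3S)-3-[(tert-butyldimethylsilyl)oxy]-2-methylbutanal | O=C[C@@H](C)[C@H](C)O[Si](C)(C)C(C)(C)C | intermediate
5 | 2-(triphenylphosphoranylidene)propanal | CC(C=O)=P(c1ccccc1)(c1ccccc1)c1ccccc1 | starting material
6 | (2E,4R,5S)-5-[(tert-butyldimethylsilyl)oxy]-2,4-dimethylhex-2-enal | O=C/C(C)=C/[C@@H](C)[C@H](C)O[Si](C)(C)C(C)(C)C | intermediate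
7 | diethyl [3-(trimethylsilyl)prop-2-yn-1-yl]phosphonate | CCOP(=O)(CC#C[Si](C)(C)C)OCC | starting material
8 | (3E,5E,7R,8S)-8-[(tert-butyldimethylsilyl)oxy]-5,7-dimethyl-1-(trimethylsilyl)nona-3,5-dien-1-yne | C[Si](C)(C)C#C/C=C/C(C)=C/[C@@H](C)[C@H](C)O[Si](C)(C)C(C)(C)C | intermediate
9 | (3E,5E,7R,8S)-8-[(tert-butyldimethylsilyl)oxy]-5,7-dimethylnona-3,5-dien-1-yne | C#C/C=C/C(C)=C/[C@@H](C)[C@H](C)O[Si](C)(C)C(C)(C)C | intermediate
10 | (S)-lactic acid | C[C@H](O)C(=O)O | starting material
11 | pivalaldehyde | CC(C)(C)C=O | starting material
12 | (2S,5S)-2-tert-butyl-5-methyl-1,3-dioxolan-4-one | C[C@@H]1O[C@H](C(C)(C)C)OC1=O | intermediate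
13 | (2S,5R)-2-tert-butyl-5-(hydroxymethyl)-5-methyl-1,3-dioxolan-4-one | C[C@]1(CO)O[C@H](C(C)(C)C)OC1=O | intermediate
14 | methyl (R)-2,3-dihydroxy-2-methylpropanoate | COC(=O)[C@](C)(O)CO | intermediate
15 | methyl (4R)-2,2,4-trimethyl-1,3-dioxolane-4-carboxylate | COC(=O)[C@]1(C)OC(C)(C)OC1 | intermediate
16 | 4-hydroxybutan-2-one | CC(=O)CCO | starting material
17 | 4-[(triethylsilyl)oxy]butan-2-one | CC(=O)CCO[Si](CC)(CC)CC | intermediate
18 | 5-[(triethylsilyl)oxy]-1-[(4R)-2,2,4-trimethyl-1,3-dioxolan-4-yl]pentane-1,3-dione | CC[Si](CC)(CC)OCCC(=O)CC(=O)[C@]1(C)OC(C)(C)OC1 | intermediate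
19 | 2-chloro-5-[(triethylsilyl)oxy]-1-[(4R)-2,2,4-trimethyl-1,3-dioxolan-4-yl]pentane-1,3-dione | CC[Si](CC)(CC)OCCC(=O)C(Cl)C(=O)[C@]1(C)OC(C)(C)OC1 | intermediate
20 | (3E)-4-chloro-5-oxo-1-[(triethylsilyl)oxy]-5-[(4R)-2,2,4-trimethyl-1,3-dioxolan-4-yl]pent-3-en-3-yl trifluoromethanesulfonate | CC[Si](CC)(CC)OCC/C(OS(=O)(=O)C(F)(F)F)=C(\Cl)C(=O)[C@]1(C)OC(C)(C)OC1 | intermediate
21 | (2E,6E,8E,10R,11S)-11-[(tert-butyldimethylsilyl)oxy]-2-chloro-8,10-dimethyl-3-{2-[(triethylsilyl)oxy]ethyl}-1-[(4R)-2,2,4-trimethyl-1,3-dioxolan-4-yl]dodeca-2,6,8-trien-4-yn-1-one | CC[Si](CC)(CC)OCC/C(C#C/C=C/C(C)=C/[C@@H](C)[C@H](C)O[Si](C)(C)C(C)(C)C)=C(\Cl)C(=O)[C@]1(C)OC(C)(C)OC1 | intermediate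
22 | (2R,4E,8E,10E,12R,13S)-13-[(tert-butyldimethylsilyl)oxy]-4-chloro-1,2-dihydroxy-5-(2-hydroxyethyl)-2,10,12-trimethyltetradeca-4,8,10-trien-6-yn-3-one | OCC/C(C#C/C=C/C(C)=C/[C@@H](C)[C@H](C)O[Si](C)(C)C(C)(C)C)=C(\Cl)C(=O)[C@](C)(O)CO | intermediate
23 | (1Z,3R)-1-{6-[(1E,3E,5R,6S)-6-[(tert-butyldimethylsilyl)oxy]-3,5-dimethylhepta-1,3-dien-1-yl]-2,3-dihydro-4H-pyran-4-ylidene}-1-chloro-3,4-dihydroxy-3-methylbutan-2-one | CC(/C=C/C1=C/C(CCO1)=C(\Cl)C(=O)[C@](C)(O)CO)=C\[C@@H](C)[C@H](C)O[Si](C)(C)C(C)(C)C | intermediate
24 | (2R,4Z)-4-{6-[(1E,3E,5R,6S)-6-[(tert-butyldimethylsilyl)oxy]-3,5-dimethylhepta-1,3-dien-1-yl]-2,3-dihydro-4H-pyran-4-ylidene}-4-chloro-2-hydroxy-2-methyl-3-oxobutanal | CC(/C=C/C1=C/C(CCO1)=C(\Cl)C(=O)[C@](C)(O)C=O)=C\[C@@H](C)[C@H](C)O[Si](C)(C)C(C)(C)C | intermediate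
25 | (7R,8R,8aS)-3-[(1E,3E,5R,6S)-6-[(tert-butyldimethylsilyl)oxy]-3,5-dimethylhepta-1,3-dien-1-yl]-5-chloro-7,8-dihydroxy-7-methyl-1,7,8,8a-tetrahydro-6H-isochromen-6-one | CC(/C=C/C1=CC2=C(Cl)C(=O)[C@](C)(O)[C@H](O)[C@@H]2CO1)=C\[C@@H](C)[C@H](C)O[Si](C)(C)C(C)(C)C | intermediate
26 | (7R,8R,8aS)-5-chloro-7,8-dihydroxy-3-[(1E,3E,5R,6S)-6-hydroxy-3,5-dimethylhepta-1,3-dien-1-yl]-7-methyl-1,7,8,8a-tetrahydro-6H-isochromen-6-one | CC(/C=C/C1=CC2=C(Cl)C(=O)[C@](C)(O)[C@H](O)[C@@H]2CO1)=C\[C@@H](C)[C@H](C)O | target

## Step count and least certain steps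

Total: 17 steps. Longest linear sequence: 11 steps (from 10 through steps 6, 7, 8 and 10–17); the side-chain branch from 1 is 10 steps (1–5, 13–17).

**Step 16 (key step).** Most likely failure: poor facial selection at C8a, because two magnesium-organised transition states compete. Closure through a chelate of O7 and O8 only, with O7 perpendicular to the dienolate, still gives the cis-diol but puts C1 trans to it. Further risks are slow γ-enolisation of the donor-stabilised dienone, E1cB dehydration of the aldolate, acyl migration in the α-ketol aldehyde, and remote enolisation along the polyene that would erode C5′. Fallback: move from kinetic to thermodynamic control at C8a. The closure of 24 would be run with excess MgBr2·OEt2, which should favour the two-oxygen chelate and give the C8a epimer of 25 F1. C8a–H is the vinylogous α-proton and C7 and C8 carry no acidic hydrogen, so F1 would then be equilibrated by reversible γ-enolisation with DBU in toluene at room temperature. The all-cis isomer is expected to be preferred: only it has the C7 hydroxyl in the carbonyl plane (hydrogen bond to O6) and the C8 hydroxyl pseudo-axial, free of the gauche contact an equatorial C8 substituent has with the C7 methyl. This fallback sets out from 24 and comes back at 25.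

**Step 12.** Most likely failure: loss of regiocontrol in the O-sulfonylation (attack at O6, or mixtures), because the two enolate oxygens differ only in steric and inductive environment. Fallback: make the C4–C4a bond by a regiodefined addition to an ynone and chlorinate afterwards.
- But-3-yn-1-ol would be silylated to 4-[(triethylsilyl)oxy]but-1-yne F2, lithiated (n-BuLi, THF, −78 °C) and acylated by 15 in the presence of BF3·OEt2 to give the ynone F3.
- Pd(OAc)2 with tris(2,6-dimethoxyphenyl)phosphine would add the terminal C–H of 9 across the triple bond of F3, placing the alkynyl group on C4a only, to give the 5-deschloro analogue of 21 F4.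
- The conditions of step 14 would convert F4 to the 5-deschloro analogue of 23 F5, and NCS would chlorinate C5, the α-carbon of the vinylogous ester, to give 23.

The cost is that chlorination must then distinguish C5 from C4 and the diene. This fallback sets out from 15 and 9 and comes back at 23.

**Step 14.** Most likely failure: incomplete hydrolysis of the dioxolane, which is deactivated by the neighbouring carbonyl, or concurrent loss of the secondary silyl ether, so that no selective window exists. Fallback: give up the silyl ether and rely on chemoselective oxidation. 21 would be deprotected fully (TFA–H2O, CH2Cl2, 0 °C; then Et3N) to the desilylated analogue of 23 F6. The neopentyl primary alcohol would be oxidised in the presence of the secondary and tertiary ones with TEMPO and PhI(OAc)2 to the desilylated analogue of 24 F7, and the conditions of step 16 applied to F7 would lead directly to 26, making step 17 unnecessary. This fallback sets out from 21 and comes back at 26.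

**Step 10.** Most likely failure: sluggish acylation of the enolate by the neopentyl-type ester, with proton transfer or β-elimination of the silyloxy group from 17 taking over on warming. Fallback: a two-stage aldol/oxidation. 15 would be reduced (i-Bu2AlH, CH2Cl2, −78 °C) to (4R)-2,2,4-trimethyl-1,3-dioxolane-4-carbaldehyde F8, the lithium enolate of 17 would add to it to give the β-hydroxy ketone F9 (either carbinol epimer), and Dess–Martin periodinane would oxidise F9 to 18. This fallback sets out from 15 and 17 and comes back at 18.

**Step 7.** Most likely failure: oligomerisation of formaldehyde and acyl transfer or over-reaction of the primary alkoxide, giving low conversion to the hydroxymethyl compound. Fallback: alkylation instead of aldol addition. The enolate of 12 would be alkylated with benzyl chloromethyl ether to (2S,5R)-5-[(benzyloxy)methyl]-2-tert-butyl-5-methyl-1,3-dioxolan-4-one F10, and hydrogenolysis (H2, Pd/C, EtOAc) at this early stage, where nothing else is reducible, would give 13. This fallback sets out from 12 and comes back at 13.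

## Further compounds

F1 | step 16 | (7R,8R,8aR)-3-[(1E,3E,5R,6S)-6-[(tert-butyldimethylsilyl)oxy]-3,5-dimethylhepta-1,3-dien-1-yl]-5-chloro-7,8-dihydroxy-7-methyl-1,7,8,8a-tetrahydro-6H-isochromen-6-one (C8a epimer of 25) | CC(/C=C/C1=CC2=C(Cl)C(=O)[C@](C)(O)[C@H](O)[C@H]2CO1)=C\[C@@H](C)[C@H](C)O[Si](C)(C)C(C)(C)C
F2 | step 12 | 4-[(triethylsilyl)oxy]but-1-yne | C#CCCO[Si](CC)(CC)CC
F3 | step 12 | 5-[(triethylsilyl)oxy]-1-[(4R)-2,2,4-trimethyl-1,3-dioxolan-4-yl]pent-2-yn-1-one | CC[Si](CC)(CC)OCCC#CC(=O)[C@]1(C)OC(C)(C)OC1
F4 | step 12 | 5-deschloro analogue of 21 (alkynyl group cis to H5) | CC[Si](CC)(CC)OCC/C(C#C/C=C/C(C)=C/[C@@H](C)[C@H](C)O[Si](C)(C)C(C)(C)C)=C\C(=O)[C@]1(C)OC(C)(C)OC1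
F5 | step 12 | 5-deschloro analogue of 23 | CC(/C=C/C1=C/C(CCO1)=C/C(=O)[C@](C)(O)CO)=C\[C@@H](C)[C@H](C)O[Si](C)(C)C(C)(C)C
F6 | step 14 | desilylated analogue of 23 (free C6′ hydroxyl) | CC(/C=C/C1=C/C(CCO1)=C(\Cl)C(=O)[C@](C)(O)CO)=C\[C@@H](C)[C@H](C)O
F7 | step 14 | desilylated analogue of 24 (free C6′ hydroxyl) | CC(/C=C/C1=C/C(CCO1)=C(\Cl)C(=O)[C@](C)(O)C=O)=C\[C@@H](C)[C@H](C)O
F8 | step 10 | (4R)-2,2,4-trimethyl-1,3-dioxolane-4-carbaldehyde | O=C[C@]1(C)OC(C)(C)OC1
F9 | step 10 | 1-hydroxy-5-[(triethylsilyl)oxy]-1-[(4R)-2,2,4-trimethyl-1,3-dioxolan-4-yl]pentan-3-one | CC[Si](CC)(CC)OCCC(=O)CC(O)[C@]1(C)OC(C)(C)OC1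
F10 | step 7 | (2S,5R)-5-[(benzyloxy)methyl]-2-tert-butyl-5-methyl-1,3-dioxolan-4-one | C[C@]1(COCc2ccccc2)O[C@H](C(C)(C)C)OC1=O
A1 | alternative 1 | open-chain ynedione with C7/C8 acetonide and C8 vinyl group | C=C[C@H]1OC(C)(C)O[C@@]1(C)C(=O)C#CCC(=O)/C=C/C(C)=C/[C@@H](C)[C@H](C)O[Si](C)(C)C(C)(C)C
A2 | alternative 1 | 1,3-diacylallene isomer of A1 | C=C[C@H]1OC(C)(C)O[C@@]1(C)C(=O)C=C=CC(=O)/C=C/C(C)=C/[C@@H](C)[C@H](C)O[Si](C)(C)C(C)(C)C
A3 | alternative 1 | 5-deschloro bicyclic core as C7/C8 acetonide, side-chain silyl ether | CC(/C=C/C1=CC2=CC(=O)[C@]3(C)OC(C)(C)O[C@@H]3[C@@H]2CO1)=C\[C@@H](C)[C@H](C)O[Si](C)(C)C(C)(C)C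
A4 | alternative 2 | open-chain α-chloro-β-ketophosphonate ynone | CCOP(=O)(OCC)C(Cl)C(=O)[C@]1(C)OC(C)(C)O[C@@H]1[C@H](CO[Si](C)(C)C(C)(C)C)C(=O)C#C/C=C/C(C)=C/[C@@H](C)[C@H](C)O[Si](C)(C)C(C)(C)C
A5 | alternative 2 | 3-alkynyl-2-chlorocyclohexenone (ring B) with side chain | CC(/C=C/C#CC1=C(Cl)C(=O)[C@]2(C)OC(C)(C)O[C@@H]2[C@@H]1CO[Si](C)(C)C(C)(C)C)=C\[C@@H](C)[C@H](C)O[Si](C)(C)C(C)(C)C
A6 | alternative 3 | ring B enol triflate with C7/C8 acetonide and free C1 hydroxyl | FC(F)(F)S(=O)(=O)OC1=C(Cl)C(=O)[C@]2(C)OC(C)(C)O[C@@H]2[C@@H]1CO
A7 | alternative 3 | (2S,3R,4E,6E)-3,5-dimethylnona-4,6-dien-8-yn-2-ol | C#C/C=C/C(C)=C/[C@@H](C)[C@H](C)O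
A8 | alternative 3 | target as its C7/C8 acetonide | CC(/C=C/C1=CC2=C(Cl)C(=O)[C@]3(C)OC(C)(C)O[C@@H]3[C@@H]2CO1)=C\[C@@H](C)[C@H](C)O
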